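**Retrosynthetic overview**

1. End game: the C7=C8/C17-OH allylic alcohol comes from a C17 aldehyde on a C6=C7 octalin (base moves the alkene into conjugation, then 1,2-reduction). The C11–C12 bond comes from a Wittig reaction of a C9 aldehyde (C11) with a C12–C16 ylide made from (R)-monomethyl 3-methylglutarate, followed by diimide saturation.
2. Key disconnection: the C8–C9 bond, cut together with C5–C10, i.e. an intramolecular Diels–Alder reaction of the acyclic trienal 12. Rings A and B form in the same step: ring A as the tether ring, ring B as the cyclohexene that the C8–C9 bond closes.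
3. Enabling feature: ring B (C5–C6–C7–C8–C9–C10) is a cyclohexene in which C9 carries C11 (raised to CHO) and C10 is the methyl-bearing fusion carbon. With the alkene parked at C6=C7, ring B is the adduct of the diene C5=C6–C7=C8 and the (E)-enal C11–C9=C10, and the four ring-A carbons C1–C4 tether the two. C17 on C8 allows the alkene to be moved to C7=C8 afterwards.
4. Trienal 12 comes from three commercial pieces: geranyl acetate (C1, C2, C3, C9, C10, C11, C20), 3-methylbuta-1,2-diene (C4, C5, C6, C18, C19; Brown reverse prenylation sets C3) and vinylboronate 10 (C7, C8, C17; oxidative Heck).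

Key step: step 7

Remark: carbons carry labdane numbers; the target is the ent-labdane (3R,5S,9S,10S,13R).
Assumption: the 3,3-dimethylallylborane made from (−)-Ipc2BH [(+)-α-pinene series] attacks the aldehyde Si face, as the parent allyl reagent of that series does.

**Step 1**
Reactants: 1 geranyl acetate
Product: 3 (2E)-3-methyl-6-oxohex-2-en-1-yl acetate, via secondary ozonide 2 (not isolated)
Conditions: O3 (1 equiv), CH2Cl2, −78 °C; then Me2S, −78 °C to rt
Reagents that add atoms: ozone, [O-][O+]=O
Why: Ozonolysis with reductive work-up: ozone adds to the electron-rich isopropylidene alkene much faster than to the alkene deactivated by the allylic acetoxy group, so one equivalent should cleave only the remote alkene and keep the (E)-allylic acetate.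

**Step 2**
Reactants: 3 (2E)-3-methyl-6-oxohex-2-en-1-yl acetate; 4 3-methylbuta-1,2-diene
Product: 7 (2E,6R)-6-hydroxy-3,7,7-trimethylnona-2,8-dien-1-yl acetate, via 3,3-dimethylallylborane 5 (not isolated), via borinate ester 6 (not isolated)
Conditions: (−)-Ipc2BH [from (+)-α-pinene and BH3·SMe2], THF, −25 °C; then 3, −78 °C; then HOCH2CH2NH2, rt
Reagents that add atoms: none
Why: Brown allylboration (reverse prenylation): Ipc2BH adds to the unsubstituted allene terminus, the resulting allylborane delivers its γ-carbon to the aldehyde through a chair six-membered transition state, and the isopinocampheyl groups direct Si-face attack, which sets C3 as (R) beside the new quaternary C4.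

**Step 3**
Reactants: 7 (2E,6R)-6-hydroxy-3,7,7-trimethylnona-2,8-dien-1-yl acetate
Product: 8 (2E,6R)-6-(tert-butyldimethylsilyloxy)-3,7,7-trimethylnona-2,8-dien-1-yl acetate
Conditions: TBSOTf, 2,6-lutidine, CH2Cl2, −78 to 0 °C
Reagents that add atoms: tert-butyldimethylsilyl trifluoromethanesulfonate, CC(C)(C)[Si](C)(C)OS(=O)(=O)C(F)(F)F
Why: Silylation with a silyl triflate is fast enough for the hindered secondary alcohol next to the quaternary carbon and leaves the acetate and both alkenes untouched.

**Step 4**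
Reactants: 8 (2E,6R)-6-(tert-butyldimethylsilyloxy)-3,7,7-trimethylnona-2,8-dien-1-yl acetate
Product: 9 (2E,6R)-6-(tert-butyldimethylsilyloxy)-3,7,7-trimethylnona-2,8-dien-1-ol
Conditions: K2CO3, MeOH, rt
Reagents that add atoms: none
Why: Base-catalysed transesterification (methanolysis) removes the acetate, the silyl ether is stable, and the free alcohol avoids an ionisable allylic ester in the palladium step that follows.

**Step 5**
Reactants: 9 (2E,6R)-6-(tert-butyldimethylsilyloxy)-3,7,7-trimethylnona-2,8-dien-1-ol; 10 (E)-tert-butyldimethyl{[3-(4,4,5,5-tetramethyl-1,3,2-dioxaborolan-2-yl)prop-2-en-1-yl]oxy}silane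
Product: 11 (2E,6R,8E,10E)-6,12-bis(tert-butyldimethylsilyloxy)-3,7,7-trimethyldodeca-2,8,10-trien-1-ol
Conditions: Pd(OAc)2 (10 mol %), 1,2-bis(phenylsulfinyl)ethane (10 mol %), 2,6-dimethyl-1,4-benzoquinone, AcOH, dioxane, 40 °C
Reagents that add atoms: none
Why: Oxidative Heck vinylation: the vinyl group passes from boron to divalent palladium and adds to the terminal carbon C6 of the monosubstituted alkene; because C4 is quaternary, β-hydride elimination can only use a C6 hydrogen, so the (E,E)-diene should form without alkene migration while the trisubstituted alkene does not insert.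

**Step 6**
Reactants: 11 (2E,6R,8E,10E)-6,12-bis(tert-butyldimethylsilyloxy)-3,7,7-trimethyldodeca-2,8,10-trien-1-ol
Product: 12 (2E,6R,8E,10E)-6,12-bis(tert-butyldimethylsilyloxy)-3,7,7-trimethyldodeca-2,8,10-trienal
Conditions: MnO2, CH2Cl2, rt
Reagents that add atoms: none
Why: MnO2 oxidation is selective for the allylic alcohol and should give the (E)-enal without touching the silyl ethers or the diene.

**Step 7**
Reactants: 12 (2E,6R,8E,10E)-6,12-bis(tert-butyldimethylsilyloxy)-3,7,7-trimethyldodeca-2,8,10-trienal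
Product: 13 trans-fused octalin aldehyde (C6=C7; 9-CHO; 8-CH2OTBS; 3-OTBS; C3/C5/C9/C10 as in the target; H8 cis to H9)
Conditions: Me2AlCl (1.2 equiv), CH2Cl2, −78 to 0 °C
Reagents that add atoms: none
Why: The Me2AlCl-bound (E)-enal C11–C9=C10 adds suprafacially to the (E,E)-diene C5=C6–C7=C8 in a concerted, asynchronous [4+2] cycloaddition in which the bond from the enal β-carbon C10 to C5 runs ahead and the C8–C9 bond then closes ring B; the closest known reaction type is the Lewis-acid-promoted intramolecular Diels–Alder reaction of 2,8,10-undecatrienals to trans-fused octalins. Ring B (C5–C6–C7–C8–C9–C10) closes as the cyclohexene of the cycloaddition, and ring A (C1–C5, C10) closes at the same time as the fused ring spanned by the four-carbon tether, which passes through a chair. C9 against C10 is set by the (E)-enal geometry (C11 cis to the C10 methyl), C5 against C10 by the endo position of the aluminium-complexed formyl group (tether exo, trans fusion), C8 (C17 cis to C11, erased later) by the (E)-C7=C8 bond, and the absolute sense by the C3 silyloxy group sitting equatorial in the tether chair. The step needs endo over exo selectivity and one diene face: the terminal Lewis-acid-activated aldehyde secures the first and the equatorial C3–OTBS group beside the C4 gem-dimethyl pair secures the second, while the gem-dimethyl (Thorpe–Ingold) effect helps the hindered C5–C10 bond to form.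

**Step 8**
Reactants: 14 (R)-5-methoxy-3-methyl-5-oxopentanoic acid
Product: 15 methyl (S)-4-iodo-3-methylbutanoate
Conditions: PhI(OAc)2, I2, cyclohexane, hν (tungsten lamp), reflux
Reagents that add atoms: iodine, II
Why: Hunsdiecker-type iododecarboxylation: the acyl hypoiodite fragments under light to a primary alkyl radical that takes up iodine, and the stereocentre, one carbon away from the radical, is not affected.

**Step 9**
Reactants: 15 methyl (S)-4-iodo-3-methylbutanoate
Product: 16 [(2S)-4-methoxy-2-methyl-4-oxobutyl]triphenylphosphonium iodide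
Conditions: PPh3, MeCN, reflux
Reagents that add atoms: triphenylphosphine, c1ccc(cc1)P(c1ccccc1)c1ccccc1
Why: SN2 quaternisation of triphenylphosphine by the primary iodide, which needs prolonged heating because of the β-branch but has no competing pathway.

**Step 10**
Reactants: 13 trans-fused octalin aldehyde; 16 [(2S)-4-methoxy-2-methyl-4-oxobutyl]triphenylphosphonium iodide
Product: 18 methyl (11Z)-3,17-bis(tert-butyldimethylsilyloxy)-ent-labda-6,11-dien-15-oate, via phosphorus ylide 17 (not isolated)
Conditions: NaN(SiMe3)2, THF, −78 °C; then 13, −78 °C to rt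
Reagents that add atoms: none
Why: Wittig olefination with a non-stabilised ylide under lithium-free conditions should give the (Z)-alkene C11=C12; C13 is not acidic and C9 keeps its equatorial formyl-derived substituent, which is also the thermodynamically preferred one.

**Step 11**
Reactants: 18 methyl (11Z)-3,17-bis(tert-butyldimethylsilyloxy)-ent-labda-6,11-dien-15-oate
Product: 19 methyl (11Z)-3,17-dihydroxy-ent-labda-6,11-dien-15-oate
Conditions: HF·pyridine, pyridine, THF, 0 °C to rt
Reagents that add atoms: none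
Why: Fluoride-driven desilylation removes both silyl ethers under buffered conditions that leave the methyl ester and the alkenes alone.

**Step 12**
Reactants: 19 methyl (11Z)-3,17-dihydroxy-ent-labda-6,11-dien-15-oate
Product: 21 methyl (11Z)-3-hydroxy-17-oxo-ent-labda-7,11-dien-15-oate, via deconjugated aldehyde 20 (not isolated)
Conditions: TEMPO (10 mol %), PhI(OAc)2, CH2Cl2, rt; then DBU, rt
Reagents that add atoms: none
Why: Oxoammonium (TEMPO) oxidation takes the primary C17 alcohol in preference to the hindered secondary C3 alcohol, and DBU then converts the β,γ-unsaturated aldehyde through its dienolate (protonation at C6) into the conjugated enal, which places the alkene at C7=C8 and removes the C8 stereocentre.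

**Step 13**
Reactants: 21 methyl (11Z)-3-hydroxy-17-oxo-ent-labda-7,11-dien-15-oate
Product: 22 methyl (11Z)-3,17-dihydroxy-ent-labda-7,11-dien-15-oate
Conditions: NaBH4, CeCl3·7H2O, MeOH, −40 °C
Reagents that add atoms: none
Why: Luche reduction gives 1,2-reduction of the enal to the allylic alcohol and does not reduce the methyl ester.

**Step 14**
Reactants: 22 methyl (11Z)-3,17-dihydroxy-ent-labda-7,11-dien-15-oate
Product: 23 methyl (3R,5S,9S,10S,13R)-3,17-dihydroxylabd-7-en-15-oate
Conditions: 2-nitrobenzenesulfonyl hydrazide, Et3N, CH2Cl2, rt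
Reagents that add atoms: none
Why: Diimide reduction transfers two hydrogens in a concerted syn fashion and reacts much faster with the disubstituted (Z)-C11=C12 alkene than with the trisubstituted C7=C8 alkene, so the allylic alcohol should survive.

**Compound list**

1 | geranyl acetate | CC(C)=CCC/C(C)=C/COC(C)=O | starting material
2 | (2E)-5-(5,5-dimethyl-1,2,4-trioxolan-3-yl)-3-methylpent-2-en-1-yl acetate (secondary ozonide) | CC(=O)OC/C=C(\C)CCC1OOC(C)(C)O1 | intermediate
3 | (2E)-3-methyl-6-oxohex-2-en-1-yl acetate | CC(=O)OC/C=C(\C)CCC=O | intermediate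
4 | 3-methylbuta-1,2-diene | CC(C)=C=C | starting material
5 | B-(3-methylbut-2-en-1-yl)diisopinocampheylborane, (+)-α-pinene series | CC(C)=CCB([C@@H]1C[C@@H]2C[C@H]([C@H]1C)C2(C)C)[C@@H]1C[C@@H]2C[C@H]([C@H]1C)C2(C)C | intermediate
6 | diisopinocampheylborinate ester of alcohol 7 | CC(=O)OC/C=C(\C)CC[C@@H](OB([C@@H]1C[C@@H]2C[C@H]([C@H]1C)C2(C)C)[C@@H]1C[C@@H]2C[C@H]([C@H]1C)C2(C)C)C(C)(C)C=C | intermediate
7 | (2E,6R)-6-hydroxy-3,7,7-trimethylnona-2,8-dien-1-yl acetate | CC(=O)OC/C=C(\C)CC[C@@H](O)C(C)(C)C=C | intermediate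
8 | (2E,6R)-6-(tert-butyldimethylsilyloxy)-3,7,7-trimethylnona-2,8-dien-1-yl acetate | CC(=O)OC/C=C(\C)CC[C@@H](O[Si](C)(C)C(C)(C)C)C(C)(C)C=C | intermediate
9 | (2E,6R)-6-(tert-butyldimethylsilyloxy)-3,7,7-trimethylnona-2,8-dien-1-ol | OC/C=C(\C)CC[C@@H](O[Si](C)(C)C(C)(C)C)C(C)(C)C=C | intermediate
10 | (E)-tert-butyldimethyl{[3-(4,4,5,5-tetramethyl-1,3,2-dioxaborolan-2-yl)prop-2-en-1-yl]oxy}silane | CC(C)(C)[Si](C)(C)OC/C=C/B1OC(C)(C)C(C)(C)O1 | starting material
11 | (2E,6R,8E,10E)-6,12-bis(tert-butyldimethylsilyloxy)-3,7,7-trimethyldodeca-2,8,10-trien-1-ol | OC/C=C(\C)CC[C@@H](O[Si](C)(C)C(C)(C)C)C(C)(C)/C=C/C=C/CO[Si](C)(C)C(C)(C)C | intermediate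
12 | (2E,6R,8E,10E)-6,12-bis(tert-butyldimethylsilyloxy)-3,7,7-trimethyldodeca-2,8,10-trienal | O=C/C=C(\C)CC[C@@H](O[Si](C)(C)C(C)(C)C)C(C)(C)/C=C/C=C/CO[Si](C)(C)C(C)(C)C | intermediate
13 | trans-fused octalin aldehyde: C6=C7; C9–CHO (C11); 10-CH3, 9-CHO, 8-CH2OTBS and 3-OTBS on one face; H5, H8 and H9 on the other | O=C[C@@H]1[C@H](CO[Si](C)(C)C(C)(C)C)C=C[C@@H]2C(C)(C)[C@H](O[Si](C)(C)C(C)(C)C)CC[C@@]12C | intermediate
14 | (R)-5-methoxy-3-methyl-5-oxopentanoic acid [(R)-monomethyl 3-methylglutarate] | COC(=O)C[C@H](C)CC(=O)O | starting material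
15 | methyl (S)-4-iodo-3-methylbutanoate | COC(=O)C[C@H](C)CI | intermediate
16 | [(2S)-4-methoxy-2-methyl-4-oxobutyl]triphenylphosphonium iodide | COC(=O)C[C@H](C)C[P+](c1ccccc1)(c1ccccc1)c1ccccc1.[I-] | intermediate
17 | methyl (3S)-3-methyl-4-(triphenyl-λ5-phosphanylidene)butanoate (ylide) | COC(=O)C[C@H](C)C=P(c1ccccc1)(c1ccccc1)c1ccccc1 | intermediate
18 | methyl (11Z)-3,17-bis(tert-butyldimethylsilyloxy)-ent-labda-6,11-dien-15-oate (ring centres as in 13; C13 as in 16) | COC(=O)C[C@H](C)/C=C\[C@@H]1[C@H](CO[Si](C)(C)C(C)(C)C)C=C[C@@H]2C(C)(C)[C@H](O[Si](C)(C)C(C)(C)C)CC[C@@]12C | intermediate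
19 | methyl (11Z)-3,17-dihydroxy-ent-labda-6,11-dien-15-oate | COC(=O)C[C@H](C)/C=C\[C@@H]1[C@H](CO)C=C[C@@H]2C(C)(C)[C@H](O)CC[C@@]12C | intermediate
20 | methyl (11Z)-3-hydroxy-17-oxo-ent-labda-6,11-dien-15-oate | COC(=O)C[C@H](C)/C=C\[C@@H]1[C@H](C=O)C=C[C@@H]2C(C)(C)[C@H](O)CC[C@@]12C | intermediate
21 | methyl (11Z)-3-hydroxy-17-oxo-ent-labda-7,11-dien-15-oate | COC(=O)C[C@H](C)/C=C\[C@@H]1C(C=O)=CC[C@@H]2C(C)(C)[C@H](O)CC[C@@]12C | intermediate
22 | methyl (11Z)-3,17-dihydroxy-ent-labda-7,11-dien-15-oate | COC(=O)C[C@H](C)/C=C\[C@@H]1C(CO)=CC[C@@H]2C(C)(C)[C@H](O)CC[C@@]12C | intermediate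
23 | methyl (3R,5S,9S,10S,13R)-3,17-dihydroxylabd-7-en-15-oate | COC(=O)C[C@H](C)CC[C@@H]1C(CO)=CC[C@@H]2C(C)(C)[C@H](O)CC[C@@]12C | target

**Totals**

Total step count: 14. Longest linear sequence: 12 (steps 1–7 and 10–14).

**Steps most likely to fail**

1. Step 7. The cycloaddition may lose endo or facial selectivity (cis-fused adducts, or adducts mismatched with C3), because the C3 silyloxy group is only homoallylic to the diene and one C10 substituent must sit syn-axial to a C4 methyl in either fusion mode. The complexed enal may also lose its (E)-geometry before it reacts. Fallback with auxiliary control, setting out from 12 and coming back at 13: Pinnick oxidation of 12 (NaClO2, NaH2PO4, 2-methylbut-2-ene) should give the trienoic acid F1. Acylation of (4R)-4-benzyl-1,3-oxazolidin-2-one (pivaloyl chloride, Et3N, LiCl, THF) should give the N-enoyl oxazolidinone F2. In its Me2AlCl chelate (CH2Cl2, −30 °C) the benzyl group shields one face of the s-cis enoyl unit; the (4R) auxiliary exposes the face that leads to the C9/C10 configuration of 13, and the endo cycloaddition should give the cycloadduct imide F3. LiBH4 (THF, MeOH) releases the auxiliary and gives the primary alcohol F4, and Dess–Martin periodinane oxidises it to 13.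

2. Step 10. Addition of the β-branched ylide to the aldehyde flanked by the quaternary C10 and the C8 substituent may be slow, so that enolisation and ylide decomposition compete; the route then also depends on the later selective saturation of C11=C12. Fallback by sp3–sp3 coupling, setting out from 13 and coming back at 23: NaBH4 reduces 13 to the primary alcohol F4, and iodine, PPh3 and imidazole convert it into the primary iodide F8. Zinc dust with LiCl in THF converts iodide 15 into the alkylzinc iodide F9. A Negishi alkyl–alkyl coupling of F8 with F9 (Ni(cod)2, s-Bu-Pybox, DMA, rt) should give the saturated-chain bis-silyl ether F10 with C11–C12 already single. HF·pyridine gives the diol F11, TEMPO/PhI(OAc)2 followed by DBU gives the conjugated enal F12, and Luche reduction gives 23 without any diimide step.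

3. Step 5. Insertion of the vinyl group next to the quaternary C4 may be slow, so that homocoupling and protodeboronation of 10 consume the boronate. Fallback by carbonyl olefination and cross-coupling, setting out from 9 and coming back at 12: MnO2 oxidises 9 to the enal F5. One equivalent of ozone (CH2Cl2, −78 °C, then Me2S) should cleave the isolated vinyl group in preference to the conjugated enal alkene and give the enedial F6. Takai olefination (CHI3, CrCl2, THF) of the unconjugated aldehyde gives the (E)-vinyl iodide F7, and Suzuki–Miyaura coupling of F7 with 10 (Pd(PPh3)4, K3PO4, THF/H2O) gives 12.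

**Further compounds**

F1 | step 7 | (2E,6R,8E,10E)-6,12-bis(tert-butyldimethylsilyloxy)-3,7,7-trimethyldodeca-2,8,10-trienoic acid | OC(=O)/C=C(\C)CC[C@@H](O[Si](C)(C)C(C)(C)C)C(C)(C)/C=C/C=C/CO[Si](C)(C)C(C)(C)C
F2 | step 7 | (4R)-4-benzyl-3-[(2E,6R,8E,10E)-6,12-bis(tert-butyldimethylsilyloxy)-3,7,7-trimethyldodeca-2,8,10-trienoyl]-1,3-oxazolidin-2-one | O=C(/C=C(\C)CC[C@@H](O[Si](C)(C)C(C)(C)C)C(C)(C)/C=C/C=C/CO[Si](C)(C)C(C)(C)C)N1[C@H](Cc2ccccc2)COC1=O
F3 | step 7 | cycloadduct imide (ring centres as in 13; acyl group on C9 bound to the (4R)-4-benzyl-2-oxo-1,3-oxazolidin-3-yl unit) | O=C([C@@H]1[C@H](CO[Si](C)(C)C(C)(C)C)C=C[C@@H]2C(C)(C)[C@H](O[Si](C)(C)C(C)(C)C)CC[C@@]12C)N1[C@H](Cc2ccccc2)COC1=O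
F4 | step 7 | primary alcohol corresponding to aldehyde 13 (C11 carbinol) | OC[C@@H]1[C@H](CO[Si](C)(C)C(C)(C)C)C=C[C@@H]2C(C)(C)[C@H](O[Si](C)(C)C(C)(C)C)CC[C@@]12C
F5 | step 5 | (2E,6R)-6-(tert-butyldimethylsilyloxy)-3,7,7-trimethylnona-2,8-dienal | O=C/C=C(\C)CC[C@@H](O[Si](C)(C)C(C)(C)C)C(C)(C)C=C
F6 | step 5 | (2E,6R)-6-(tert-butyldimethylsilyloxy)-3,7,7-trimethyloct-2-enedial | O=C/C=C(\C)CC[C@@H](O[Si](C)(C)C(C)(C)C)C(C)(C)C=O
F7 | step 5 | (2E,6R,8E)-6-(tert-butyldimethylsilyloxy)-9-iodo-3,7,7-trimethylnona-2,8-dienal | O=C/C=C(\C)CC[C@@H](O[Si](C)(C)C(C)(C)C)C(C)(C)/C=C/I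
F8 | step 10 | primary iodide corresponding to alcohol F4 (C11 iodide) | IC[C@@H]1[C@H](CO[Si](C)(C)C(C)(C)C)C=C[C@@H]2C(C)(C)[C@H](O[Si](C)(C)C(C)(C)C)CC[C@@]12C
F9 | step 10 | [(2S)-4-methoxy-2-methyl-4-oxobutyl]zinc iodide | COC(=O)C[C@H](C)C[Zn]I
F10 | step 10 | methyl 3,17-bis(tert-butyldimethylsilyloxy)-ent-labd-6-en-15-oate (ring centres as in 13; C13 as in the target) | COC(=O)C[C@H](C)CC[C@@H]1[C@H](CO[Si](C)(C)C(C)(C)C)C=C[C@@H]2C(C)(C)[C@H](O[Si](C)(C)C(C)(C)C)CC[C@@]12C
F11 | step 10 | methyl 3,17-dihydroxy-ent-labd-6-en-15-oate | COC(=O)C[C@H](C)CC[C@@H]1[C@H](CO)C=C[C@@H]2C(C)(C)[C@H](O)CC[C@@]12C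
F12 | step 10 | methyl 3-hydroxy-17-oxo-ent-labd-7-en-15-oate | COC(=O)C[C@H](C)CC[C@@H]1C(C=O)=CC[C@@H]2C(C)(C)[C@H](O)CC[C@@]12C
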